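**Plan**

- Retrosynthetic cuts, in order: the three O–CH3 ethers on ring A (the methylphloroglucinol ring) are put back; the ring A–C(=O) bond of the 3-phenylpropanoyl group; the four C–CH3 bonds at the two quaternary carbons of ring B (the tetramethylcyclohexanetrione); the bond from the methine carbon to ring A; the methine–CH2 bond of the phenethyl chain.
- Enabling feature: ring B is an enolised cyclohexane-1,3,5-trione. One carbon between two C–O carbons carries the methine and the other two are C(CH3)2. Atom for atom this is a 2-substituted benzene-1,3,5-triol whose two ring CH carbons have each taken up two methyl groups, so ring B can be carried as an aromatic triol until late.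
- Forward order: no ring is closed at any stage, since both six-membered carbocycles are bought as aromatics. A ring B aldehyde takes up the phenethyl chain (Grignard), ring A (2,4,6-trimethoxytoluene) is joined at the benzylic carbon, ring B is unmasked and dearomatised by fourfold C-methylation, ring A is acylated at its last free carbon, and its ethers are cleaved.
- Stereochemistry: the single stereocentre (R in the target) is set in step 3, where a chiral binaphthyl hydrogen phosphate controls the face of an o-quinone methide attacked by ring A. It carries no acidic hydrogen afterwards and is taken unchanged through steps 4 to 7.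

Key step: step 5

Assumption: the sense of induction of the phosphoric acid on this quinone methide cannot be derived from first principles. The acid is defined as whichever antipode gives the S diarylmethine of step 3.

Remark: the descriptor of the stereocentre is S while ring B is aromatic and R once ring B is a trione. Only the priority order changes, not the spatial arrangement.

**Route**

Step 1
Reactants: 1 2,4,6-trihydroxybenzaldehyde; 2 benzyl bromide
Product: 3 2,4-bis(benzyloxy)-6-hydroxybenzaldehyde
Conditions: BnBr (2.05 equiv), K2CO3 (2.2 equiv), DMF, 0 °C to rt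
Reagents that add atoms: benzyl bromide, BrCc1ccccc1
Why: Williamson ether synthesis in which the para hydroxyl and one ortho hydroxyl are benzylated while the remaining ortho hydroxyl, hydrogen-bonded to the formyl oxygen and therefore the least nucleophilic, should stay free.

Step 2
Reactants: 3 2,4-bis(benzyloxy)-6-hydroxybenzaldehyde; 4 2-phenylethylmagnesium chloride
Product: 5 rac-3,5-bis(benzyloxy)-2-(1-hydroxy-3-phenylpropyl)phenol
Conditions: PhCH2CH2MgCl (3 equiv, THF solution), THF, −20 to 0 °C; sat. aq. NH4Cl; used crude
Reagents that add atoms: 2-phenylethylmagnesium chloride, Cl[Mg]CCc1ccccc1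
Why: Grignard addition to a salicylaldehyde, the first equivalent being spent on the phenol, should give the o-hydroxybenzylic alcohol as a magnesium chelate that survives a neutral quench; the racemic carbinol centre is erased in step 3.

Step 3
Reactants: 5 rac-3,5-bis(benzyloxy)-2-(1-hydroxy-3-phenylpropyl)phenol; 6 2,4,6-trimethoxytoluene
Product: 8 3,5-bis(benzyloxy)-2-[(1S)-3-phenyl-1-(2,4,6-trimethoxy-3-methylphenyl)propyl]phenol, via o-quinone methide 7 (not isolated)
Conditions: 6 (3 equiv), 3,3'-bis(2,4,6-triisopropylphenyl)-1,1'-binaphthyl-2,2'-diyl hydrogen phosphate (10 mol %, antipode chosen for the S configuration of 8), 4 Å MS, toluene, 0 °C, slow addition of 5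
Reagents that add atoms: 2,4,6-trimethoxytoluene, Cc1c(OC)cc(OC)cc1OC
Why: Chiral phosphoric acid catalysed Friedel–Crafts alkylation of an electron-rich arene by an o-quinone methide formed through acid-promoted dehydration of the o-hydroxybenzylic alcohol; the neighbouring benzyloxy group should fix the alkylidene geometry, the acid stays hydrogen-bonded to the quinone methide oxygen, and its 3,3'-aryl groups leave one face of the exocyclic carbon open to either of the two equivalent free carbons of 6, which sets the S stereocentre.

Step 4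
Reactants: 8 3,5-bis(benzyloxy)-2-[(1S)-3-phenyl-1-(2,4,6-trimethoxy-3-methylphenyl)propyl]phenol
Product: 9 2-[(1S)-3-phenyl-1-(2,4,6-trimethoxy-3-methylphenyl)propyl]benzene-1,3,5-triol
Conditions: H2 (1 atm), Pd/C (10 wt %), EtOAc/MeOH, rt; filtered under argon
Reagents that add atoms: none
Why: Catalytic hydrogenolysis of the two aryl benzyl ethers under neutral conditions should free ring B while the methyl ethers of ring A, the phenyl rings and the diarylmethine, which is sensitive to protic acid, are left alone.

Step 5
Reactants: 9 2-[(1S)-3-phenyl-1-(2,4,6-trimethoxy-3-methylphenyl)propyl]benzene-1,3,5-triol; 10 iodomethane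
Product: 14 5-hydroxy-2,2,6,6-tetramethyl-4-[(1R)-3-phenyl-1-(2,4,6-trimethoxy-3-methylphenyl)propyl]cyclohex-4-ene-1,3-dione, via monomethyl triol 11 (not isolated), via dimethyl triol 12 (not isolated), via trimethyl dienone 13 (not isolated)
Conditions: NaOMe (6 equiv), MeI (4.4 equiv, in portions), degassed MeOH, argon, 0 to 40 °C; then cold 1 M HCl
Reagents that add atoms: iodomethane, CI
Why: Sodium methoxide converts the trihydroxyphenyl ring B into a polyphenoxide whose two unsubstituted ring carbons displace iodide from iodomethane (SN2 C-alkylation of an ambident phenoxide); the first two C–CH3 bonds leave the ring aromatic (11, 12), the third and fourth turn the same two carbons into C(CH3)2 and so dearomatise ring B to the trione, which rests as the enolate of a vinylogous acid until the acid quench. The closest known reaction is the exhaustive C-methylation of phloroglucinol and of 2-acylphloroglucinols with iodomethane and sodium methoxide to syncarpic acid-type 4,4,6,6-tetramethylcyclohexane-1,3,5-triones. No ring is closed and no stereocentre is made; the diarylmethine has no acidic hydrogen and no leaving group under methoxide, so its spatial arrangement should be kept. C- over O-methylation is favoured by the protic solvent and the sodium counter-ion, which hold the oxyanions in hydrogen bonds and ion pairs. Site selectivity rests on the substrate: ring A carries only methyl ethers and cannot form a phenoxide, the third nucleophilic carbon of ring B is shielded by the branched methine with its di-ortho-methoxylated ring A, and the product enolate is a weak nucleophile, so with 4.4 equivalents of iodomethane the reaction should end after the fourth methyl group.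

Step 6
Reactants: 14 5-hydroxy-2,2,6,6-tetramethyl-4-[(1R)-3-phenyl-1-(2,4,6-trimethoxy-3-methylphenyl)propyl]cyclohex-4-ene-1,3-dione; 15 3-phenylpropanoyl chloride
Product: 16 5-hydroxy-2,2,6,6-tetramethyl-4-{(1R)-3-phenyl-1-[2,4,6-trimethoxy-3-methyl-5-(3-phenylpropanoyl)phenyl]propyl}cyclohex-4-ene-1,3-dione
Conditions: TiCl4 (3 equiv), PhCH2CH2COCl (1.5 equiv), CH2Cl2, −20 to 0 °C; cold 1 M HCl
Reagents that add atoms: 3-phenylpropanoyl chloride, O=C(Cl)CCc1ccccc1
Why: Friedel–Crafts acylation should go to the only free carbon of ring A, which is activated by three methoxy groups, because the two phenyl rings are far less nucleophilic, ring B is no longer aromatic, and the triketone enol is held as a titanium chelate that is released on work-up.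

Step 7
Reactants: 16 5-hydroxy-2,2,6,6-tetramethyl-4-{(1R)-3-phenyl-1-[2,4,6-trimethoxy-3-methyl-5-(3-phenylpropanoyl)phenyl]propyl}cyclohex-4-ene-1,3-dione
Product: 17 5-hydroxy-2,2,6,6-tetramethyl-4-{(1R)-3-phenyl-1-[2,4,6-trihydroxy-3-methyl-5-(3-phenylpropanoyl)phenyl]propyl}cyclohex-4-ene-1,3-dione (CNP0236721.1)
Conditions: BBr3 (8 equiv), CH2Cl2, −78 to 0 °C; ice water, no basic wash
Reagents that add atoms: none
Why: Lewis acid cleavage of aryl methyl ethers, in which the two ethers ortho to the ketone should go first through chelation and the third at 0 °C; the ketone and the trione are inert to BBr3, and the low temperature and base-free work-up are chosen to disfavour dehydrative closure of a new phenol onto the enol and retro-Michael loss of the trione from the stereocentre.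

**Compound list**

1 | 2,4,6-trihydroxybenzaldehyde | O=Cc1c(O)cc(O)cc1O | starting material
2 | benzyl bromide | BrCc1ccccc1 | starting material
3 | 2,4-bis(benzyloxy)-6-hydroxybenzaldehyde | O=Cc1c(O)cc(OCc2ccccc2)cc1OCc1ccccc1 | intermediate
4 | 2-phenylethylmagnesium chloride | Cl[Mg]CCc1ccccc1 | starting material
5 | rac-3,5-bis(benzyloxy)-2-(1-hydroxy-3-phenylpropyl)phenol | OC(CCc1ccccc1)c1c(O)cc(OCc2ccccc2)cc1OCc1ccccc1 | intermediate
6 | 2,4,6-trimethoxytoluene | Cc1c(OC)cc(OC)cc1OC | starting material
7 | 3,5-bis(benzyloxy)-6-(3-phenylpropylidene)cyclohexa-2,4-dien-1-one (o-quinone methide) | O=C1C=C(OCc2ccccc2)C=C(OCc2ccccc2)C1=CCCc1ccccc1 | intermediate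
8 | 3,5-bis(benzyloxy)-2-[(1S)-3-phenyl-1-(2,4,6-trimethoxy-3-methylphenyl)propyl]phenol | Cc1c(OC)cc(OC)c([C@@H](CCc2ccccc2)c2c(O)cc(OCc3ccccc3)cc2OCc2ccccc2)c1OC | intermediate
9 | 2-[(1S)-3-phenyl-1-(2,4,6-trimethoxy-3-methylphenyl)propyl]benzene-1,3,5-triol | Cc1c(OC)cc(OC)c([C@@H](CCc2ccccc2)c2c(O)cc(O)cc2O)c1OC | intermediate
10 | iodomethane | CI | starting material
11 | 2-methyl-4-[(1S)-3-phenyl-1-(2,4,6-trimethoxy-3-methylphenyl)propyl]benzene-1,3,5-triol (monomethyl triol) | Cc1c(OC)cc(OC)c([C@@H](CCc2ccccc2)c2c(O)cc(O)c(C)c2O)c1OC | intermediate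
12 | 2,4-dimethyl-6-[(1S)-3-phenyl-1-(2,4,6-trimethoxy-3-methylphenyl)propyl]benzene-1,3,5-triol (dimethyl triol) | Cc1c(OC)cc(OC)c([C@@H](CCc2ccccc2)c2c(O)c(C)c(O)c(C)c2O)c1OC | intermediate
13 | 3,5-dihydroxy-4,6,6-trimethyl-2-[(1R)-3-phenyl-1-(2,4,6-trimethoxy-3-methylphenyl)propyl]cyclohexa-2,4-dien-1-one (trimethyl dienone) | Cc1c(OC)cc(OC)c([C@@H](CCc2ccccc2)C2=C(O)C(C)=C(O)C(C)(C)C2=O)c1OC | intermediate
14 | 5-hydroxy-2,2,6,6-tetramethyl-4-[(1R)-3-phenyl-1-(2,4,6-trimethoxy-3-methylphenyl)propyl]cyclohex-4-ene-1,3-dione | Cc1c(OC)cc(OC)c([C@@H](CCc2ccccc2)C2=C(O)C(C)(C)C(=O)C(C)(C)C2=O)c1OC | intermediate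
15 | 3-phenylpropanoyl chloride | O=C(Cl)CCc1ccccc1 | starting material
16 | 5-hydroxy-2,2,6,6-tetramethyl-4-{(1R)-3-phenyl-1-[2,4,6-trimethoxy-3-methyl-5-(3-phenylpropanoyl)phenyl]propyl}cyclohex-4-ene-1,3-dione | Cc1c(OC)c(C(=O)CCc2ccccc2)c(OC)c([C@@H](CCc2ccccc2)C2=C(O)C(C)(C)C(=O)C(C)(C)C2=O)c1OC | intermediate
17 | 5-hydroxy-2,2,6,6-tetramethyl-4-{(1R)-3-phenyl-1-[2,4,6-trihydroxy-3-methyl-5-(3-phenylpropanoyl)phenyl]propyl}cyclohex-4-ene-1,3-dione | Cc1c(O)c(C(=O)CCc2ccccc2)c(O)c([C@@H](CCc2ccccc2)C2=C(O)C(C)(C)C(=O)C(C)(C)C2=O)c1O | target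

**Step count and risks**

Total steps: 7. Longest linear sequence: 7 steps (1 → 3 → 5 → 8 → 9 → 14 → 16 → 17).

Steps most likely to fail:

1. Step 3. The nucleophile offers the catalyst no hydrogen-bond donor, so discrimination between the two faces of the quinone methide may be poor. The quinone methide may also alkylate the electron-rich ring B of the carbinol or of the product instead of 6.
Fallback, setting out from 5 and 6 and coming back at 8: the alkylation is run without induction (diphenyl hydrogen phosphate (PhO)2P(O)OH 10 mol %, toluene, rt, excess 6), which should give racemic 3,5-bis(benzyloxy)-2-[3-phenyl-1-(2,4,6-trimethoxy-3-methylphenyl)propyl]phenol F1. Its phenol is esterified with (1S)-camphanic chloride (Et3N, 4-(dimethylamino)pyridine, CH2Cl2) to two diastereomers. These are 3,5-bis(benzyloxy)-2-[(1S)-3-phenyl-1-(2,4,6-trimethoxy-3-methylphenyl)propyl]phenyl (1S,4R)-camphanate F2 and its (1R)-propyl epimer F3, which are separated by chromatography or crystallisation. Methanolysis of F2 (K2CO3 cat., MeOH, rt) should release 8 as a single enantiomer.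

2. Step 5. Methylation may not stop cleanly: it may run on to the ring carbon that bears the diarylmethine, go to oxygen and give enol ethers, or stall at partly methylated stages.
Fallback, setting out from 9 and coming back at 12 and from there at 14: two of the four methyl groups are brought in as aminomethyl groups. A double Mannich reaction of 9 (aq. CH2O, Me2NH, EtOH, rt) at the two free ring carbons should give 2,4-bis[(dimethylamino)methyl]-6-[(1S)-3-phenyl-1-(2,4,6-trimethoxy-3-methylphenyl)propyl]benzene-1,3,5-triol F4. Hydrogenolysis of its benzylic C–N bonds (H2, Pd/C, MeOH, 50 °C) should give the dimethyl triol 12 as an isolated compound. Only the two dearomatising methylations are then left for iodomethane (2.2 equiv, NaOMe, MeOH), which should give 14 by way of 13.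

3. Step 6. Attack at the ring A carbon flanked by two methoxy groups may be slow. Acid-induced cleavage of the bond between ring A and the methine (retro-Friedel–Crafts, with loss of configuration) or premature ether cleavage may then outrun the acylation.
Fallback, setting out from 14 and coming back at 17: the order of the last two operations is exchanged. BBr3 (CH2Cl2, −78 to 0 °C) first cleaves the three methyl ethers of 14 to 5-hydroxy-2,2,6,6-tetramethyl-4-[(1R)-3-phenyl-1-(2,4,6-trihydroxy-3-methylphenyl)propyl]cyclohex-4-ene-1,3-dione F5. Its free methylphloroglucinol ring is more nucleophilic and less hindered at its one free carbon. It is then C-acylated with 15 (TiCl4, CH2Cl2, −20 °C), the classical acylation of a free phloroglucinol, to give 17 directly.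

**Further compounds**

F1 | step 3 | rac-3,5-bis(benzyloxy)-2-[3-phenyl-1-(2,4,6-trimethoxy-3-methylphenyl)propyl]phenol | Cc1c(OC)cc(OC)c(C(CCc2ccccc2)c2c(O)cc(OCc3ccccc3)cc2OCc2ccccc2)c1OC
F2 | step 3 | 3,5-bis(benzyloxy)-2-[(1S)-3-phenyl-1-(2,4,6-trimethoxy-3-methylphenyl)propyl]phenyl (1S,4R)-4,7,7-trimethyl-3-oxo-2-oxabicyclo[2.2.1]heptane-1-carboxylate | Cc1c(OC)cc(OC)c([C@@H](CCc2ccccc2)c2c(OC(=O)[C@@]34CC[C@@](C)(C(=O)O3)C4(C)C)cc(OCc3ccccc3)cc2OCc2ccccc2)c1OC
F3 | step 3 | 3,5-bis(benzyloxy)-2-[(1R)-3-phenyl-1-(2,4,6-trimethoxy-3-methylphenyl)propyl]phenyl (1S,4R)-4,7,7-trimethyl-3-oxo-2-oxabicyclo[2.2.1]heptane-1-carboxylate | Cc1c(OC)cc(OC)c([C@H](CCc2ccccc2)c2c(OC(=O)[C@@]34CC[C@@](C)(C(=O)O3)C4(C)C)cc(OCc3ccccc3)cc2OCc2ccccc2)c1OC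
F4 | step 5 | 2,4-bis[(dimethylamino)methyl]-6-[(1S)-3-phenyl-1-(2,4,6-trimethoxy-3-methylphenyl)propyl]benzene-1,3,5-triol | Cc1c(OC)cc(OC)c([C@@H](CCc2ccccc2)c2c(O)c(CN(C)C)c(O)c(CN(C)C)c2O)c1OC
F5 | step 6 | 5-hydroxy-2,2,6,6-tetramethyl-4-[(1R)-3-phenyl-1-(2,4,6-trihydroxy-3-methylphenyl)propyl]cyclohex-4-ene-1,3-dione | Cc1c(O)cc(O)c([C@@H](CCc2ccccc2)C2=C(O)C(C)(C)C(=O)C(C)(C)C2=O)c1O
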